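**Retrosynthetic overview**
1. The target is luteolin carrying a 6-carboxy-2,3-dihydroxyphenyl ring (ring D) at C8. All six phenols travel as benzyl ethers and are freed last by neutral hydrogenolysis, so the 7-OH/CO2H pair never meets acid or heat and does not lactonise.
2. CO2H comes from CHO (Pinnick). The C8–aryl bond comes from a Suzuki–Miyaura coupling of a flavone-8-boronate with 3,4-bis(benzyloxy)-2-bromobenzaldehyde, made in three steps from isovanillin.
3. Pyranone ring C comes from oxidative cyclisation of a 2'-hydroxy-3'-iodochalcone. The chalcone C(alpha)=C(beta) bond comes from the intermolecular Claisen–Schmidt aldol condensation of the ring A methyl ketone with the ring B aldehyde, which is the key fragment union.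
4. Rings A, B and D are bought as arenes (phloroacetophenone, 3,4-bis(benzyloxy)benzaldehyde, isovanillin). Ring C is the only ring built, and it is closed before the biaryl bond is made.

Assumption: the SMILES has no stereodescriptor and no stereocentre; the hindered C8–aryl axis is the only stereogenic element and is left undefined, so the compound is made as drawn, with the axis neither controlled nor resolved.

**Step 1**
Reactants: 1 2,4,6-trihydroxyacetophenone
Product: 2 1-[2,4-bis(benzyloxy)-6-hydroxyphenyl]ethan-1-one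
Conditions: BnBr (2.1 equiv), K2CO3 (2.2 equiv), acetone, reflux, 12 h
Reagents that add atoms: benzyl bromide, BrCc1ccccc1
Why: Williamson ether synthesis; after the para and one ortho hydroxyl are alkylated, the last hydroxyl is locked in a hydrogen bond to the acetyl group and stays free when the bromide is limited to two equivalents.

**Step 2**
Reactants: 2 1-[2,4-bis(benzyloxy)-6-hydroxyphenyl]ethan-1-one
Product: 3 1-[4,6-bis(benzyloxy)-2-hydroxy-3-iodophenyl]ethan-1-one
Conditions: NIS (1.05 equiv), TFA (10 mol %), MeCN/CH2Cl2, 0 °C to rt, dark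
Reagents that add atoms: N-iodosuccinimide, O=C1CCC(=O)N1I
Why: Electrophilic aromatic iodination; both free ring positions are activated by three oxygens, but the one next to the small free OH is far less crowded than the one between two benzyloxy groups, so iodine enters at C3, the future C8.

**Step 3**
Reactants: 3 1-[4,6-bis(benzyloxy)-2-hydroxy-3-iodophenyl]ethan-1-one; 4 3,4-bis(benzyloxy)benzaldehyde
Product: 6 (E)-1-[4,6-bis(benzyloxy)-2-hydroxy-3-iodophenyl]-3-[3,4-bis(benzyloxy)phenyl]prop-2-en-1-one, via aldol adduct 5 (not isolated)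
Conditions: KOH (50% aq, 12 equiv), EtOH/THF 1:1, rt, 36 h; then 1 M HCl, 0 °C
Reagents that add atoms: none
Why: Claisen–Schmidt crossed aldol condensation; only 3 can enolise and only 4 is a good acceptor, and E1cB loss of water from 5 gives the conjugated (E)-enone, erasing the racemic carbinol centre of 5.

**Step 4**
Reactants: 6 (E)-1-[4,6-bis(benzyloxy)-2-hydroxy-3-iodophenyl]-3-[3,4-bis(benzyloxy)phenyl]prop-2-en-1-one
Product: 9 5,7-bis(benzyloxy)-2-[3,4-bis(benzyloxy)phenyl]-8-iodo-4H-chromen-4-one, via flavanone 7 (not isolated), via 3-iodoflavanone 8 (not isolated)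
Conditions: I2 (10 mol %), DMSO, 125 °C, 2–3 h; aq Na2S2O3 wash
Reagents that add atoms: none
Why: Iodine/DMSO oxidative cyclisation of a 2'-hydroxychalcone (oxa-Michael closure, alpha-iodination, loss of HI); DMSO re-oxidises HI at once, which spares the benzyl ethers and the aryl iodide, and the transient centres of 7 and 8 vanish on aromatisation.

**Step 5**
Reactants: 9 5,7-bis(benzyloxy)-2-[3,4-bis(benzyloxy)phenyl]-8-iodo-4H-chromen-4-one
Product: 10 5,7-bis(benzyloxy)-2-[3,4-bis(benzyloxy)phenyl]-8-(4,4,5,5-tetramethyl-1,3,2-dioxaborolan-2-yl)-4H-chromen-4-one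
Conditions: B2pin2 (1.5 equiv), PdCl2(dppf) (5 mol %), KOAc (3 equiv), 1,4-dioxane, 90 °C, 12 h
Reagents that add atoms: bis(pinacolato)diboron, CC1(C)OB(OC1(C)C)B1OC(C)(C)C(C)(C)O1
Why: Miyaura borylation; the aryl iodide adds readily to zerovalent palladium, and the weak base KOAc drives boron transfer without opening the pyranone or triggering homocoupling.

**Step 6**
Reactants: 11 3-hydroxy-4-methoxybenzaldehyde (isovanillin)
Product: 12 2-bromo-3-hydroxy-4-methoxybenzaldehyde
Conditions: Br2 (1.05 equiv), NaOAc (2 equiv), Fe powder (5 mol %), AcOH, rt, 2 h; pour on ice water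
Reagents that add atoms: bromine, BrBr
Why: Electrophilic aromatic bromination directed ortho to the free phenol; in isovanillin this reliably gives the 2-bromo isomer, which crystallises from the quench.

**Step 7**
Reactants: 12 2-bromo-3-hydroxy-4-methoxybenzaldehyde
Product: 14 2-bromo-3,4-dihydroxybenzaldehyde, via cyclic bromoborate 13 (not isolated)
Conditions: BBr3 (1.5 equiv), CH2Cl2, −78 °C to rt, 4 h; then ice water
Reagents that add atoms: none
Why: Lewis-acid aryl methyl ether cleavage; boron first binds the neighbouring phenol, bromide then removes the methyl group, and the resulting five-membered borate 13 is hydrolysed at work-up.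

**Step 8**
Reactants: 14 2-bromo-3,4-dihydroxybenzaldehyde
Product: 15 3,4-bis(benzyloxy)-2-bromobenzaldehyde
Conditions: BnBr (2.3 equiv), K2CO3 (2.5 equiv), DMF, 50 °C, 6 h
Reagents that add atoms: benzyl bromide, BrCc1ccccc1
Why: Williamson ether synthesis on both acidic catechol hydroxyls; neither the aldehyde nor the aryl bromide reacts with carbonate.

**Step 9**
Reactants: 10 5,7-bis(benzyloxy)-2-[3,4-bis(benzyloxy)phenyl]-8-(4,4,5,5-tetramethyl-1,3,2-dioxaborolan-2-yl)-4H-chromen-4-one; 15 3,4-bis(benzyloxy)-2-bromobenzaldehyde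
Product: 16 3,4-bis(benzyloxy)-2-{5,7-bis(benzyloxy)-2-[3,4-bis(benzyloxy)phenyl]-4-oxo-4H-chromen-8-yl}benzaldehyde
Conditions: Pd(OAc)2 (5 mol %), SPhos (10 mol %), K3PO4 (3 equiv), toluene/H2O 10:1, 90 °C, 16 h, degassed
Reagents that add atoms: none
Why: Suzuki–Miyaura cross-coupling; the ortho formyl group speeds addition of the bromide to zerovalent palladium, SPhos is the proven ligand for tetra-ortho-substituted biaryls, and the new axis forms without control, as the target leaves it undefined.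

**Step 10**
Reactants: 16 3,4-bis(benzyloxy)-2-{5,7-bis(benzyloxy)-2-[3,4-bis(benzyloxy)phenyl]-4-oxo-4H-chromen-8-yl}benzaldehyde
Product: 17 3,4-bis(benzyloxy)-2-{5,7-bis(benzyloxy)-2-[3,4-bis(benzyloxy)phenyl]-4-oxo-4H-chromen-8-yl}benzoic acid
Conditions: NaClO2 (3 equiv), NaH2PO4 (4 equiv), 2-methyl-2-butene (20 equiv), tBuOH/THF/H2O, 0 °C to rt, 4 h
Reagents that add atoms: sodium chlorite, [Na+].[O-][Cl+][O-]
Why: Pinnick oxidation; chlorous acid oxidises only the aldehyde, and the alkene traps hypochlorous acid before it can chlorinate the electron-rich rings or the enone.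

**Step 11**
Reactants: 17 3,4-bis(benzyloxy)-2-{5,7-bis(benzyloxy)-2-[3,4-bis(benzyloxy)phenyl]-4-oxo-4H-chromen-8-yl}benzoic acid
Product: 18 2-[2-(3,4-dihydroxyphenyl)-5,7-dihydroxy-4-oxo-4H-chromen-8-yl]-3,4-dihydroxybenzoic acid (target)
Conditions: H2 (1 atm), 10% Pd/C, THF/MeOH 1:1, rt, 12 h; filter under Ar, evaporate below 30 °C, Sephadex LH-20 (MeOH)
Reagents that add atoms: none
Why: Catalytic hydrogenolysis of six benzyl aryl ethers under neutral conditions; the flavone double bond resists hydrogen at one atmosphere, and without acid or heat the free acid does not close onto the 7-OH.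

**Compound list**
1 | 2,4,6-trihydroxyacetophenone | CC(=O)c1c(O)cc(O)cc1O | starting material
2 | 1-[2,4-bis(benzyloxy)-6-hydroxyphenyl]ethan-1-one | CC(=O)c1c(O)cc(OCc2ccccc2)cc1OCc1ccccc1 | intermediate
3 | 1-[4,6-bis(benzyloxy)-2-hydroxy-3-iodophenyl]ethan-1-one | CC(=O)c1c(O)c(I)c(OCc2ccccc2)cc1OCc1ccccc1 | intermediate
4 | 3,4-bis(benzyloxy)benzaldehyde | O=Cc1ccc(OCc2ccccc2)c(OCc2ccccc2)c1 | starting material
5 | aldol adduct, 1-[4,6-bis(benzyloxy)-2-hydroxy-3-iodophenyl]-3-[3,4-bis(benzyloxy)phenyl]-3-hydroxypropan-1-one (racemic, not isolated) | O=C(CC(O)c1ccc(OCc2ccccc2)c(OCc2ccccc2)c1)c1c(O)c(I)c(OCc2ccccc2)cc1OCc1ccccc1 | intermediate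
6 | (E)-1-[4,6-bis(benzyloxy)-2-hydroxy-3-iodophenyl]-3-[3,4-bis(benzyloxy)phenyl]prop-2-en-1-one | O=C(/C=C/c1ccc(OCc2ccccc2)c(OCc2ccccc2)c1)c1c(O)c(I)c(OCc2ccccc2)cc1OCc1ccccc1 | intermediate
7 | flavanone, 5,7-bis(benzyloxy)-2-[3,4-bis(benzyloxy)phenyl]-8-iodochroman-4-one (racemic, not isolated) | O=C1CC(c2ccc(OCc3ccccc3)c(OCc3ccccc3)c2)Oc2c(I)c(OCc3ccccc3)cc(OCc3ccccc3)c21 | intermediate
8 | 3-iodoflavanone, 5,7-bis(benzyloxy)-2-[3,4-bis(benzyloxy)phenyl]-3,8-diiodochroman-4-one (racemic, not isolated) | O=C1C(I)C(c2ccc(OCc3ccccc3)c(OCc3ccccc3)c2)Oc2c(I)c(OCc3ccccc3)cc(OCc3ccccc3)c21 | intermediate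
9 | 5,7-bis(benzyloxy)-2-[3,4-bis(benzyloxy)phenyl]-8-iodo-4H-chromen-4-one | O=c1cc(-c2ccc(OCc3ccccc3)c(OCc3ccccc3)c2)oc2c(I)c(OCc3ccccc3)cc(OCc3ccccc3)c12 | intermediate
10 | 5,7-bis(benzyloxy)-2-[3,4-bis(benzyloxy)phenyl]-8-(4,4,5,5-tetramethyl-1,3,2-dioxaborolan-2-yl)-4H-chromen-4-one | O=c1cc(-c2ccc(OCc3ccccc3)c(OCc3ccccc3)c2)oc2c(B3OC(C)(C)C(C)(C)O3)c(OCc3ccccc3)cc(OCc3ccccc3)c12 | intermediate
11 | 3-hydroxy-4-methoxybenzaldehyde (isovanillin) | COc1ccc(C=O)cc1O | starting material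
12 | 2-bromo-3-hydroxy-4-methoxybenzaldehyde | COc1ccc(C=O)c(Br)c1O | intermediate
13 | cyclic bromoborate, 2,4-dibromo-1,3,2-benzodioxaborole-5-carbaldehyde (not isolated) | O=Cc1ccc2OB(Br)Oc2c1Br | intermediate
14 | 2-bromo-3,4-dihydroxybenzaldehyde | O=Cc1ccc(O)c(O)c1Br | intermediate
15 | 3,4-bis(benzyloxy)-2-bromobenzaldehyde | O=Cc1ccc(OCc2ccccc2)c(OCc2ccccc2)c1Br | intermediate
16 | 3,4-bis(benzyloxy)-2-{5,7-bis(benzyloxy)-2-[3,4-bis(benzyloxy)phenyl]-4-oxo-4H-chromen-8-yl}benzaldehyde (axis racemic) | O=Cc1ccc(OCc2ccccc2)c(OCc2ccccc2)c1-c1c(OCc2ccccc2)cc(OCc2ccccc2)c2c(=O)cc(-c3ccc(OCc4ccccc4)c(OCc4ccccc4)c3)oc12 | intermediate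
17 | 3,4-bis(benzyloxy)-2-{5,7-bis(benzyloxy)-2-[3,4-bis(benzyloxy)phenyl]-4-oxo-4H-chromen-8-yl}benzoic acid (axis racemic) | O=C(O)c1ccc(OCc2ccccc2)c(OCc2ccccc2)c1-c1c(OCc2ccccc2)cc(OCc2ccccc2)c2c(=O)cc(-c3ccc(OCc4ccccc4)c(OCc4ccccc4)c3)oc12 | intermediate
18 | 2-[2-(3,4-dihydroxyphenyl)-5,7-dihydroxy-4-oxo-4H-chromen-8-yl]-3,4-dihydroxybenzoic acid | O=C(O)c1ccc(O)c(O)c1-c1c(O)cc(O)c2c(=O)cc(-c3ccc(O)c(O)c3)oc12 | target

**Totals**
Total step count: 11.
Longest linear sequence: 8 steps (steps 1, 2, 3, 4, 5, 9, 10, 11). Steps 6–8 form the convergent side branch.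

**Three steps most likely to fail**

Step 9 (tetra-ortho-substituted Suzuki coupling). Protodeboronation of 10 may outrun the slow transmetalation.
- The fallback reverses the polarity and changes the metal to zinc (Negishi coupling). It sets out from 15 and 9 and comes back at 16.
- Aldehyde 15 is protected with ethylene glycol (cat. pTsOH, toluene, Dean–Stark) as 2-[3,4-bis(benzyloxy)-2-bromophenyl]-1,3-dioxolane F1.
- Bromine–lithium exchange (nBuLi, THF, −78 °C) gives the aryllithium F2. ZnCl2 turns it at once into the arylzinc chloride F3.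
- F3 tolerates the chromenone and is coupled with iodide 9 (Pd2(dba)3, RuPhos, THF, 65 °C) to the biaryl dioxolane F4.
- 1 M HCl in THF at rt unmasks aldehyde 16.

Step 5 (borylation of a di-ortho-oxygenated aryl iodide). Reduction of the carbon–iodine bond can compete with boron transfer.
- The fallback drops palladium for iodine–lithium exchange with in situ trapping. It sets out from 9 and comes back at 10.
- nBuLi is added at −95 °C to a THF/toluene solution of 9 and B(OiPr)3.
- The short-lived 8-lithioflavone F5 is caught before it can attack a chromenone and becomes the lithium aryl(triisopropoxy)borate F6.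
- Pinacol and AcOH at rt convert this to boronate 10.

Step 4 (oxidative cyclisation). Partial loss of the 5-O-benzyl group or of the aryl iodine by HI at 125 °C is possible.
- The fallback is a non-oxidative 1,3-diketone route that replaces steps 3 and 4. It sets out from 3 and 4 and comes back at 9.
- Aldehyde 4 is oxidised (NaClO2, NaH2PO4, 2-methyl-2-butene) to 3,4-bis(benzyloxy)benzoic acid F7.
- (COCl)2 with cat. DMF in CH2Cl2 gives 3,4-bis(benzyloxy)benzoyl chloride F8.
- Ketone 3 is doubly deprotonated with LiN(SiMe3)2 (4 equiv, THF, −78 °C) and C-acylated by the chloride in a crossed Claisen condensation. The product is the 1,3-diketone 1-[4,6-bis(benzyloxy)-2-hydroxy-3-iodophenyl]-3-[3,4-bis(benzyloxy)phenyl]propane-1,3-dione F9.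
- Cat. pTsOH in toluene at 90 °C closes and dehydrates it to flavone 9.

**Further compounds**
F1 | step 9 | 2-[3,4-bis(benzyloxy)-2-bromophenyl]-1,3-dioxolane | Brc1c(C2OCCO2)ccc(OCc2ccccc2)c1OCc1ccccc1
F2 | step 9 | [2,3-bis(benzyloxy)-6-(1,3-dioxolan-2-yl)phenyl]lithium | [Li]c1c(C2OCCO2)ccc(OCc2ccccc2)c1OCc1ccccc1
F3 | step 9 | [2,3-bis(benzyloxy)-6-(1,3-dioxolan-2-yl)phenyl]zinc chloride | Cl[Zn]c1c(C2OCCO2)ccc(OCc2ccccc2)c1OCc1ccccc1
F4 | step 9 | 5,7-bis(benzyloxy)-2-[3,4-bis(benzyloxy)phenyl]-8-[2,3-bis(benzyloxy)-6-(1,3-dioxolan-2-yl)phenyl]-4H-chromen-4-one | O=c1cc(-c2ccc(OCc3ccccc3)c(OCc3ccccc3)c2)oc2c(-c3c(C4OCCO4)ccc(OCc4ccccc4)c3OCc3ccccc3)c(OCc3ccccc3)cc(OCc3ccccc3)c12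
F5 | step 5 | {5,7-bis(benzyloxy)-2-[3,4-bis(benzyloxy)phenyl]-4-oxo-4H-chromen-8-yl}lithium | O=c1cc(-c2ccc(OCc3ccccc3)c(OCc3ccccc3)c2)oc2c([Li])c(OCc3ccccc3)cc(OCc3ccccc3)c12
F6 | step 5 | lithium {5,7-bis(benzyloxy)-2-[3,4-bis(benzyloxy)phenyl]-4-oxo-4H-chromen-8-yl}tri(propan-2-yloxy)borate | [Li+].O=c1cc(-c2ccc(OCc3ccccc3)c(OCc3ccccc3)c2)oc2c([B-](OC(C)C)(OC(C)C)OC(C)C)c(OCc3ccccc3)cc(OCc3ccccc3)c12
F7 | step 4 | 3,4-bis(benzyloxy)benzoic acid | O=C(O)c1ccc(OCc2ccccc2)c(OCc2ccccc2)c1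
F8 | step 4 | 3,4-bis(benzyloxy)benzoyl chloride | O=C(Cl)c1ccc(OCc2ccccc2)c(OCc2ccccc2)c1
F9 | step 4 | 1-[4,6-bis(benzyloxy)-2-hydroxy-3-iodophenyl]-3-[3,4-bis(benzyloxy)phenyl]propane-1,3-dione | O=C(CC(=O)c1ccc(OCc2ccccc2)c(OCc2ccccc2)c1)c1c(O)c(I)c(OCc2ccccc2)cc1OCc1ccccc1
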